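**Retrosynthetic overview**
- Numbering: ring A = C5–C6=C7(acetyl)–C8(=O)–C9(O-angeloyl)–C10(OH); ring B = C10–C1–C2–C3(OAc)–C4(Me)–C5(Me); β is the face of the C5 methyl. The strategy rests on the C8/C9 oxygen pair of ring A lying beside the quaternary, methyl-bearing fusion carbon C5, which is the imprint of 2-methoxy-5-methyl-1,4-benzoquinone reacting as a dienophile at its methylated C5=C10 bond.
- Late disconnections: C7 acetyl (Stille coupling on the α-iodoenone), C9 angelate and C3 acetate, the C6=C7–C8=O enone (1,3-carbonyl transposition of the C6 vinylogous ester), C9–OH (hydroxyl-directed reduction), C3–OH (ketone reduction), C10–OH (enolate hydroxylation).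
- Key disconnection: C4–C5 and C1–C10, an endo [4+2] cycloaddition of the quinone with (Z)-3-(triisopropylsilyloxy)penta-1,3-diene under a chiral BINOL–titanium Lewis acid. It sets C5 and C10 (cis) and C4 (trans to the C5 methyl); C4 is corrected later by epimerisation through the C3 ketone.
- Ring order: ring A enters intact as the quinone; ring B is the only ring formed, in the cycloaddition.

Key step: step 3

Assumption: the (S)-BINOL–titanium complex is taken to shield the quinone face that leads to 5 as drawn; should it favour the mirror image, (R)-BINOL is used with no other change.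

Step 1
Reactants: 1 2-methoxy-5-methylphenol
Product: 2 2-methoxy-5-methyl-1,4-benzoquinone
Conditions: (KSO3)2NO (Fremy's salt), KH2PO4, H2O/acetone, 0 °C to rt
Reagents that add atoms: potassium nitrosodisulfonate, [K+].[K+].[O]N(S(=O)(=O)[O-])S(=O)(=O)[O-]
Why: Teuber oxidation: the nitrosodisulfonate radical oxidises the phenol to its phenoxyl radical and traps it at the free para position, and collapse of that adduct gives the para-quinone; no stereocentre is involved.

Step 2
Reactants: 3 pent-1-en-3-one
Product: 4 (Z)-3-(triisopropylsilyloxy)penta-1,3-diene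
Conditions: i-Pr3SiOTf, Et3N, CH2Cl2, 0 °C to rt
Reagents that add atoms: triisopropylsilyl trifluoromethanesulfonate, CC(C)[Si](OS(=O)(=O)C(F)(F)F)(C(C)C)C(C)C
Why: Soft enolisation (silyl triflate activation of the carbonyl, deprotonation of the ethyl side by the amine) gives the conjugated silyl dienol ether, and the (Z)-geometry with the methyl anti to the vinyl group is the usual outcome for ethyl ketones under these conditions and is the geometry that can reach the s-cis conformation.

Step 3
Reactants: 2 2-methoxy-5-methyl-1,4-benzoquinone; 4 (Z)-3-(triisopropylsilyloxy)penta-1,3-diene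
Product: 5 cis-fused adduct 8-methoxy-4α,5β-dimethyl-3-(triisopropylsilyloxy)decalin-2,7-diene-6,9-dione with 10β-H
Conditions: TiCl2(OiPr)2 (10 mol%), (S)-BINOL (10 mol%), 4 Å MS, CH2Cl2, −78 to −30 °C
Reagents that add atoms: none
Why: The titanium centre binds the quinone in a bidentate way through the C9 carbonyl and the methoxy oxygen, which lowers the LUMO and makes C5, the β-carbon of the activated C9 enone, the most electrophilic site, so a concerted but asynchronous normal-demand [4+2] cycloaddition starts at C5 with the enol-ether β-carbon of the diene (the CH–CH3 terminus, future C4) and completes the C1–C10 bond in the same suprafacial event. The closest known reaction type is the chiral titanium–BINOL (and related chiral Lewis acid) quinone Diels–Alder reaction, together with Lewis-acid-promoted diene additions to the methylated double bond of this same quinone. Ring B is closed by the intermolecular [4+2] cycloaddition itself, both σ-bonds being made across the diene termini with no separate cyclisation. C5 and C10 should emerge cis because addition to the quinone double bond is suprafacial, C4 should carry its methyl trans to the C5 methyl because the outside methyl of the (Z)-enol ether passes through an endo transition state, and the absolute sense is set by the BINOL ligand shielding one face of the chelated quinone. The step needs site selectivity (the methoxy group turns the other double bond into an electron-rich vinylogous ester), regioselectivity (chelation plus the polarity of the 2-silyloxy diene), endo selectivity (secondary overlap with the quinone carbonyls under Lewis acid catalysis) and enantioface selectivity (catalyst control).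

Step 4
Reactants: 5 cis-fused adduct
Product: 7 10β-hydroxy-8-methoxy-4α,5β-dimethyl-3-(triisopropylsilyloxy)decalin-2,7-diene-6,9-dione (cis-fused), via potassium enolate 6 (not isolated)
Conditions: KN(SiMe3)2, THF, −78 °C; then 2-(phenylsulfonyl)-3-phenyloxaziridine, −78 °C; AcOH quench
Reagents that add atoms: 2-(phenylsulfonyl)-3-phenyloxaziridine, O=S(=O)(c1ccccc1)N1OC1c1ccccc1
Why: Enolate α-hydroxylation with an N-sulfonyloxaziridine: with C3 masked as the silyl enol ether, C10–H is the only enolisable position, and oxygen should be delivered to the β face of the planar enolate because the α face of C10 is screened by the pseudo-axial α-methyl at C4 (1,3-syn to the incoming reagent) and by the fold of ring B, so the hydroxyl replaces the hydrogen and the cis fusion is kept.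

Step 5
Reactants: 7 10β-hydroxy silyl enol ether
Product: 9 10β-hydroxy-8-methoxy-4β,5β-dimethyldecal-7-ene-3,6,9-trione, via 4α-methyl triketone 8 (not isolated)
Conditions: Bu4NF, AcOH, THF, 0 °C; then DBU (0.3 equiv), CH2Cl2, rt
Reagents that add atoms: none
Why: Fluoride desilylation gives the C3 ketone 8 without touching C4, and amidine-catalysed α-epimerisation through the C3(4)-enolate then equilibrates C4; 9 should be favoured because the ring-B chair with the C5 methyl axial holds its C4 methyl equatorial, whereas 8 must either stand that methyl axial and 1,3-syn to C9 or flip to the chair with an axial C10 oxygen, where the equatorial C4 methyl meets the C6 carbonyl oxygen (peri strain), and any remaining 8 is separated and re-equilibrated.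

Step 6
Reactants: 9 4β,5β-dimethyl triketone
Product: 10 9α,10β-dihydroxy-8-methoxy-4β,5β-dimethyldecal-7-ene-3,6-dione
Conditions: Me4NBH(OAc)3, MeCN/AcOH, −30 to 0 °C
Reagents that add atoms: none
Why: Hydroxyl-directed triacetoxyborohydride reduction (Evans–Saksena type): the reagent exchanges an acetate for the C10 hydroxyl and passes hydride intramolecularly to the neighbouring C9 carbonyl on the β face, which should set the 9α-hydroxyl trans to the 10β-hydroxyl, while the undirected C3 ketone and the electron-rich C6 vinylogous ester carbonyl are left alone at low temperature.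

Step 7
Reactants: 10 9α,10β-diol diketone
Product: 11 3β,9α,10β-trihydroxy-8-methoxy-4β,5β-dimethyldecal-7-en-6-one
Conditions: NaBH4, MeOH/CH2Cl2, −40 to −20 °C
Reagents that add atoms: none
Why: Borohydride reduction, chemoselective for the saturated C3 ketone over the vinylogous ester carbonyl at C6; hydride should enter from the α face, away from the β-methyl groups on C4 and C5, which gives the 3β-alcohol cis to the C4 methyl.

Step 8
Reactants: 11 3β,9α,10β-triol
Product: 12 3β-acetoxy-9α,10β-dihydroxy-8-methoxy-4β,5β-dimethyldecal-7-en-6-one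
Conditions: Ac2O (1.1 equiv), pyridine, CH2Cl2, −20 to 0 °C
Reagents that add atoms: acetic anhydride, CC(=O)OC(C)=O
Why: Rate-selective acylation: the C3 hydroxyl, flanked by a methylene and a methine, should react with acetic anhydride/pyridine faster than the C9 hydroxyl wedged between the fully substituted C10 and C8, and faster than the tertiary C10 hydroxyl.

Step 9
Reactants: 12 3β-acetate 9α,10β-diol; 13 angelic acid ((Z)-2-methylbut-2-enoic acid)
Product: 15 3β-acetoxy-9α-angeloyloxy-10β-hydroxy-8-methoxy-4β,5β-dimethyldecal-7-en-6-one, via angelic 2,4,6-trichlorobenzoic anhydride 14 (not isolated)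
Conditions: 13, 2,4,6-trichlorobenzoyl chloride, Et3N, toluene, rt; then 12, 75 °C
Reagents that add atoms: none
Why: Yamaguchi-type mixed-anhydride esterification: the hindered alcohol attacks the angeloyl carbonyl of 14 because the aroyl carbonyl is shielded by its two ortho chlorines, and leaving out a nucleophilic acyl-transfer catalyst avoids the conjugate addition–elimination that turns angelates into tiglates; the tertiary C10 hydroxyl does not react.

Step 10
Reactants: 15 3β-acetate 9α-angelate vinylogous ester
Product: 17 3β-acetoxy-9α-angeloyloxy-10β-hydroxy-4β,5β-dimethyldecal-6-en-8-one, via C6 allylic alcohol 16 (not isolated)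
Conditions: NaBH4, CeCl3·7H2O, MeOH, −20 to 0 °C; then 1 M HCl, THF, 0 °C to rt
Reagents that add atoms: water, O
Why: Luche 1,2-reduction of the vinylogous ester carbonyl followed by acid-induced 1,3-carbonyl transposition (Stork–Danheiser type): the allylic C6 hydroxyl of 16 ionises to the methoxy-stabilised allyl cation, water adds at C8 and methanol is lost, giving the C6=C7–C8=O enone; the C6 configuration of 16 is immaterial and no stereocentre of 17 is touched.

Step 11
Reactants: 17 C6-ene-8-one
Product: 18 7-iodo-3β-acetoxy-9α-angeloyloxy-10β-hydroxy-4β,5β-dimethyldecal-6-en-8-one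
Conditions: I2, pyridine/CH2Cl2, 0 °C to rt
Reagents that add atoms: iodine, II
Why: Amine-promoted α-iodination of an enone (conjugate addition of pyridine at C6, iodination of the resulting enolate at C7, elimination of pyridine; Baylis–Hillman-type sequence), which works on 4,4-disubstituted cyclohexenones, while the electron-poor angelate double bond is inert to iodine.

Step 12
Reactants: 18 7-iodo enone
Product: 20 CNP0196241.1, via 1-ethoxyvinyl enone 19 (not isolated)
Conditions: tributyl(1-ethoxyvinyl)stannane, Pd2(dba)3, AsPh3, CuI, NMP, rt; then 0.5 M HCl, THF, 0 °C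
Reagents that add atoms: tributyl(1-ethoxyvinyl)stannane, CCCC[Sn](CCCC)(CCCC)C(=C)OCC; water, O
Why: Stille coupling of the α-iodoenone with an acetyl-anion equivalent (copper-accelerated), followed by mild acid hydrolysis of enol ether 19 to the methyl ketone; no stereocentre is formed or disturbed.

**Compound list**
1 | 2-methoxy-5-methylphenol | COc1ccc(C)cc1O | starting material
2 | 2-methoxy-5-methyl-1,4-benzoquinone | COC1=CC(=O)C(C)=CC1=O | intermediate
3 | pent-1-en-3-one | CCC(=O)C=C | starting material
4 | (Z)-3-(triisopropylsilyloxy)penta-1,3-diene | C=C/C(=C/C)O[Si](C(C)C)(C(C)C)C(C)C | intermediate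
5 | cis-fused adduct, 8-methoxy-4α,5β-dimethyl-3-(triisopropylsilyloxy)decalin-2,7-diene-6,9-dione, 10β-H | O=C1C(OC)=CC(=O)[C@]2(C)[C@H](C)C(O[Si](C(C)C)(C(C)C)C(C)C)=CC[C@H]12 | intermediate
6 | potassium C9(10)-enolate of 5 (not isolated) | [K+].[O-]C=1C(OC)=CC(=O)[C@]2(C)[C@H](C)C(O[Si](C(C)C)(C(C)C)C(C)C)=CCC2=1 | intermediate
7 | 10β-hydroxy-8-methoxy-4α,5β-dimethyl-3-(triisopropylsilyloxy)decalin-2,7-diene-6,9-dione | O=C1C(OC)=CC(=O)[C@]2(C)[C@H](C)C(O[Si](C(C)C)(C(C)C)C(C)C)=CC[C@]12O | intermediate
8 | 10β-hydroxy-8-methoxy-4α,5β-dimethyldecal-7-ene-3,6,9-trione (not isolated) | O=C1C(OC)=CC(=O)[C@]2(C)[C@H](C)C(=O)CC[C@]12O | intermediate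
9 | 10β-hydroxy-8-methoxy-4β,5β-dimethyldecal-7-ene-3,6,9-trione | O=C1C(OC)=CC(=O)[C@]2(C)[C@@H](C)C(=O)CC[C@]12O | intermediate
10 | 9α,10β-dihydroxy-8-methoxy-4β,5β-dimethyldecal-7-ene-3,6-dione | O[C@@H]1C(OC)=CC(=O)[C@]2(C)[C@@H](C)C(=O)CC[C@]12O | intermediate
11 | 3β,9α,10β-trihydroxy-8-methoxy-4β,5β-dimethyldecal-7-en-6-one | O[C@@H]1C(OC)=CC(=O)[C@]2(C)[C@@H](C)[C@@H](O)CC[C@]12O | intermediate
12 | 3β-acetoxy-9α,10β-dihydroxy-8-methoxy-4β,5β-dimethyldecal-7-en-6-one | O[C@@H]1C(OC)=CC(=O)[C@]2(C)[C@@H](C)[C@@H](OC(C)=O)CC[C@]12O | intermediate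
13 | angelic acid, (Z)-2-methylbut-2-enoic acid | C/C=C(/C)C(=O)O | starting material
14 | angelic 2,4,6-trichlorobenzoic anhydride (not isolated) | C/C=C(/C)C(=O)OC(=O)c1c(Cl)cc(Cl)cc1Cl | intermediate
15 | 3β-acetoxy-9α-angeloyloxy-10β-hydroxy-8-methoxy-4β,5β-dimethyldecal-7-en-6-one | C/C=C(/C)C(=O)O[C@@H]1C(OC)=CC(=O)[C@]2(C)[C@@H](C)[C@@H](OC(C)=O)CC[C@]12O | intermediate
16 | 3β-acetoxy-9α-angeloyloxy-8-methoxy-4β,5β-dimethyldecal-7-ene-6,10β-diol, C6 configuration left open (not isolated) | C/C=C(/C)C(=O)O[C@@H]1C(OC)=CC(O)[C@]2(C)[C@@H](C)[C@@H](OC(C)=O)CC[C@]12O | intermediate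
17 | 3β-acetoxy-9α-angeloyloxy-10β-hydroxy-4β,5β-dimethyldecal-6-en-8-one | C/C=C(/C)C(=O)O[C@@H]1C(=O)C=C[C@]2(C)[C@@H](C)[C@@H](OC(C)=O)CC[C@]12O | intermediate
18 | 7-iodo-3β-acetoxy-9α-angeloyloxy-10β-hydroxy-4β,5β-dimethyldecal-6-en-8-one | C/C=C(/C)C(=O)O[C@@H]1C(=O)C(I)=C[C@]2(C)[C@@H](C)[C@@H](OC(C)=O)CC[C@]12O | intermediate
19 | 7-(1-ethoxyvinyl)-3β-acetoxy-9α-angeloyloxy-10β-hydroxy-4β,5β-dimethyldecal-6-en-8-one (not isolated) | C/C=C(/C)C(=O)O[C@@H]1C(=O)C(C(=C)OCC)=C[C@]2(C)[C@@H](C)[C@@H](OC(C)=O)CC[C@]12O | intermediate
20 | CNP0196241.1, 7-acetyl-3β-acetoxy-9α-angeloyloxy-10β-hydroxy-4β,5β-dimethyldecal-6-en-8-one, (3S,4R,5R,9S,10R) in the skeleton numbering | C/C=C(/C)C(=O)O[C@@H]1C(=O)C(C(C)=O)=C[C@]2(C)[C@@H](C)[C@@H](OC(C)=O)CC[C@]12O | target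

Total step count: 12
Longest linear sequence: 11 steps (1 → 2 → 5 → 7 → 9 → 10 → 11 → 12 → 15 → 17 → 18 → 20)

**Steps most likely to fail**

Risk 1 (step 5): the base-mediated equilibrium at C4 may settle near parity instead of on the side of 9, and prolonged exposure to base invites an α-ketol shift of the C9/C10 unit. The fallback replaces thermodynamic by kinetic control and sets out from 8, isolated after the buffered desilylation alone. Me3SiCl/NaI/Et3N in MeCN should convert 8 into the more substituted C3–C4 trimethylsilyl enol ether with silylation of the C10 hydroxyl, the bis-silyl compound F1. One equivalent of CF3CO2H in CH2Cl2 at −78 °C should then protonate C4 axially, anti to the pseudo-axial C5 methyl of the half-chair, with the β face further screened by the C10 silyl ether, to give the 10-O-trimethylsilyl ether of the cis-dimethyl triketone F2. HF·pyridine in MeCN at 0 °C removes the silyl ether and the route is rejoined at 9.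

Risk 2 (step 3): enantioface discrimination may be eroded by an uncatalysed or stepwise Mukaiyama–Michael background pathway, and incomplete chelation would let the diene attack C10 instead of C5. The fallback replaces asymmetric catalysis by resolution and sets out from 2 and 4. The cycloaddition is run with the achiral chelating Lewis acid SnCl4 in CH2Cl2 at −78 °C, which should give the same endo adduct as a racemate, that is 5 together with its mirror image ent-5 F3. The enantiomers are separated by preparative supercritical-fluid chromatography on an amylose tris(3,5-dimethylphenylcarbamate) phase, and the route is rejoined at 5.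

Risk 3 (step 9): the angeloyl unit may isomerise to the (E)-tigloyl isomer during activation, or acylation of the hindered C9 hydroxyl may stall. The fallback builds the (Z)-alkene after acylation and sets out from 12. Esterification with 2-(diphenoxyphosphoryl)propanoic acid (EDC·HCl, DMAP, CH2Cl2) should give the C9 phosphonopropionate F4. A (Z)-selective Horner–Wadsworth–Emmons reaction of F4 with acetaldehyde under NaI/DBU in THF at −78 to 0 °C, conditions that leave the tertiary hydroxyl alone, should then give the angelate, and the route is rejoined at 15.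

**Further compounds**
F1 | step 5 | 10β-(trimethylsilyloxy)-3-(trimethylsilyloxy)-8-methoxy-4,5β-dimethyldecalin-3,7-diene-6,9-dione | O=C1C(OC)=CC(=O)[C@]2(C)C(C)=C(O[Si](C)(C)C)CC[C@]12O[Si](C)(C)C
F2 | step 5 | 10β-(trimethylsilyloxy)-8-methoxy-4β,5β-dimethyldecal-7-ene-3,6,9-trione | O=C1C(OC)=CC(=O)[C@]2(C)[C@@H](C)C(=O)CC[C@]12O[Si](C)(C)C
F3 | step 3 | ent-5, mirror image of adduct 5 | O=C1C(OC)=CC(=O)[C@@]2(C)[C@@H](C)C(O[Si](C(C)C)(C(C)C)C(C)C)=CC[C@@H]12
F4 | step 9 | 9α-[2-(diphenoxyphosphoryl)propanoyloxy]-3β-acetoxy-10β-hydroxy-8-methoxy-4β,5β-dimethyldecal-7-en-6-one | CC(P(=O)(Oc1ccccc1)Oc1ccccc1)C(=O)O[C@@H]1C(OC)=CC(=O)[C@]2(C)[C@@H](C)[C@@H](OC(C)=O)CC[C@]12O
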